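Start with the ratio.

| setting | ochre | amber | green | zeta | theta |
|---|---|---|---|---|---|
| electrophile | 0.63 M | 0.63 M | 0.63 M | 0.63 M | 0.63 M |
| nucleophile | 1.4 M | 1.5 M | 1.3 M | 1.10 M | 1.70 M |
| remark | run made earlier | run made earlier | run made earlier |  |  |
| time |  |  |  | 20 min | 20 min |

| run | time / min | electrophile / % | product / % |
|---|---|---|---|
| ochre | 4.00 | 56.3 | 43.7 |
| ochre | 8.00 | 38.4 | 61.9 |
| ochre | 12.0 | 28.2 | 71.9 |
| ochre | 15.0 | 23.5 | 76.6 |
| ochre | 20.0 | 17.2 | 81.6 |
| amber | 1.50 | 76.3 | 23.7 |
| amber | 3.00 | 61.4 | 38.8 |
| amber | 6.00 | 43.1 | 56.4 |
| amber | 10.0 | 29.7 | 70.1 |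
| amber | 20.0 | 14.7 | 84.4 |
| green | 4.00 | 58.6 | 41.3 |
| green | 8.00 | 40.8 | 58.8 |
| green | 12.0 | 32.0 | 68.8 |
| green | 15.0 | 26.8 | 73.5 |
| green | 20.0 | 21.2 | 78.7 |

(each reading ± 0.3 percentage points)

- the earlier runs were read with a standard deviation of 0.3 percentage points

* part of the electrophile that has reacted at the end, zeta
* part of the electrophile that has reacted at the end, theta
* what raising the concentration of nucleophile from its lowest to its highest value here does to the part of the electrophile that has reacted (changes below 5 percentage points count as none) (it falls / no change / it rises)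

What does one electrophile cost? I count two nucleophile for each electrophile lost, so the excess x, meaning c(nucleophile) minus twice c(electrophile), keeps its charged value through a flask, and a negative x makes the nucleophile the limiting reagent.

What can be carried from run to run? If the rate is second order in the pair, the common logarithm of r = c(nucleophile)/c(electrophile) moves in a straight line with time, at a slope proportional to x. Amber, whose excess of 0.240 M is wider than ochre's, takes r from 2.38 to 4.59 by 20.0 min, the time asked. That gives the decade yield, the powers of ten gained by r per molar of excess in that time: 1.19 M⁻¹.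

But zeta's excess is −0.160 M; does the rule survive a negative sign? It does, since r then falls, from 1.75 to 1.13, and c(electrophile) is x divided by r minus two, so I reckon 70.9% reacted. Theta, with 0.440 M, reaches r = 8.99 and 90.0%.

The forecast, “Taking two nucleophile consumed per electrophile”, gives 70.7% for zeta and 89.8% for theta, and says it rises; my figures differ from these by 0.20 points and 0.20 points.

The flask gives 70.6% for zeta and 89.7% for theta, and it rises by 19 points.

    nucleophile + acid set free ⇌ idle adduct, settled at all times (K = 24.5 M⁻¹)
    nucleophile + acid set free ⇌ protonated nucleophile, settled at all times (K = 1110 M⁻¹)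
    electrophile + nucleophile → acid set free + product (k = 0.134 M⁻¹ min⁻¹)

In theta at 20.0 min, the second nucleophile stands as protonated nucleophile, 0.552 M, against 8.72 × 10⁻⁴ M of acid set free. For a neighbour flask, theta charged with 1.1 M of electrophile, the excess is −0.500 M, so the decade yield takes r down to 0.393, which reckons 28.3% of the electrophile left; that neighbour flask has 28.4% of its electrophile left at 20.0 min.

The data are simulated on assumed constants; the scatter is artificial.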